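**Retrosynthetic overview**
1. Key disconnection: the C1–O bond. A catalytic enantioselective γ-C–H benzoyloxylation of achiral β-cyclocitral (ring A) sets C1, and every other stereocentre is relayed from it.
2. Ring B: the C9–C10 bond comes from an acid-mediated Friedel–Crafts conjugate cyclisation of an aryl enone, anti to the C1 ester. Hydride reduction of the 6-ketone then gives the axial 6α-oxygen.
3. Ring C is bought as an anisole. Birch reduction and enol ether hydrolysis (C12–O from water) unmask the Δ8(9)-12-ketone.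
4. Ring D: the C11–C15 bond comes from a boron aldol with propynal. C12 is reduced before ring closure, and the C13–C16 bond is made by 5-exo-dig radical cyclisation.
5. The last step is allylic oxidation at C15. Ring order: A (bought), C (bought arene), B, D.

Assumption: atoms are numbered as in podocarpane/ent-kaurane (C15–C17 are the three carbons of propynal). α is the face of the C20 methyl group on C10 and β is the opposite face.

**Step 1**
Reactants: 1 β-cyclocitral
Product: 2 (1S)-3-formyl-2,4,4-trimethylcyclohex-2-en-1-yl benzoate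
Conditions: (PhCO2)2 (1.2 equiv), 9-amino-9-deoxy-epi-cupreine or 9-amino-9-deoxy-epi-cupreidine (20 mol %, the one of appropriate handedness to give (1S)-2), Cl3CCO2H (40 mol %), BHT (10 mol %), toluene, 0 °C
Reagents that add atoms: dibenzoyl peroxide O=C(OOC(=O)c1ccccc1)c1ccccc1
Why: Proposed new method: the chiral primary amine condenses with the hindered enal to an iminium ion whose only acidic hydrogens are γ-hydrogens, so it tautomerises to the more substituted endocyclic dienamine, whose α-carbon (C5) is blocked by the neighbouring gem-dimethyl group and whose γ-carbon (C1) therefore attacks the O–O bond of the peroxide, held on one face by a hydrogen bond to the 6'-OH of the catalyst, which forms the C1–O bond and sets (S)-C1 (both quasi-enantiomeric amines are available, and one calibration run settles the choice); the closest known reaction types are the amine-catalysed α-benzoyloxylation of aldehydes and ketones with dibenzoyl peroxide and the dienamine γ-amination and γ-alkylation of enals.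

**Step 2**
Reactants: 2 (1S)-3-formyl-2,4,4-trimethylcyclohex-2-en-1-yl benzoate; 3 4-methoxybenzyl chloride
Product: 5 (1S)-3-[1-hydroxy-2-(4-methoxyphenyl)ethyl]-2,4,4-trimethylcyclohex-2-en-1-yl benzoate (both C6 epimers), via 4-methoxybenzylzinc chloride 4 (not isolated)
Conditions: 3, Zn, LiCl, THF, 25 °C; then 2, MgCl2, 0 → 25 °C; aq NH4Cl
Reagents that add atoms: none
Why: This is a 1,2-addition of a benzylic organozinc reagent to an aldehyde, which spares the benzoate that a Grignard reagent would attack, and the new carbinol centre C6 forms as a mixture that step 3 erases.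

**Step 3**
Reactants: 5 (1S)-3-[1-hydroxy-2-(4-methoxyphenyl)ethyl]-2,4,4-trimethylcyclohex-2-en-1-yl benzoate
Product: 6 (1S)-3-[(4-methoxyphenyl)acetyl]-2,4,4-trimethylcyclohex-2-en-1-yl benzoate
Conditions: Dess–Martin periodinane, CH2Cl2, 0 → 23 °C
Reagents that add atoms: none
Why: Dess–Martin oxidation turns the secondary allylic alcohol into the enone under neutral conditions, so the allylic benzoate and C1 are untouched.

**Step 4**
Reactants: 6 (1S)-3-[(4-methoxyphenyl)acetyl]-2,4,4-trimethylcyclohex-2-en-1-yl benzoate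
Product: 7 1α-benzoyloxy-12-methoxy-5β,10α-podocarpa-8,11,13-trien-6-one
Conditions: TfOH (2 equiv), CH2Cl2–HFIP 4:1, −20 → 0 °C
Reagents that add atoms: none
Why: In this intramolecular Friedel–Crafts conjugate alkylation the protonated carbonyl suppresses ionisation of the C1 ester, the arene attacks C10 on the face anti to the benzoate (which shields its own face, also by transient acyloxonium participation) so that C9 is trans and C20 cis to O1, and the enol is protonated at C5 opposite the new angular methyl group to give the trans-fused ketone.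

**Step 5**
Reactants: 7 1α-benzoyloxy-12-methoxy-5β,10α-podocarpa-8,11,13-trien-6-one
Product: 8 12-methoxy-5β,10α-podocarpa-8,11,13-triene-1α,6α-diol
Conditions: LiAlH4, THF, 0 → 23 °C
Reagents that add atoms: none
Why: In this hydride reduction the α face of the 6-ketone is closed by the axial C20 and C4 methyl groups, so hydride enters from the β face and gives the axial 6α-alcohol, and the benzoate is cleaved in the same operation.

**Step 6**
Reactants: 8 12-methoxy-5β,10α-podocarpa-8,11,13-triene-1α,6α-diol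
Product: 9 12-methoxy-5β,10α-podocarpa-8,12-diene-1α,6α-diol
Conditions: Li, NH3(l), THF, t-BuOH, −78 → −33 °C; then NH4Cl
Reagents that add atoms: none
Why: Birch reduction of the dialkylanisole gives the 1,4-diene with the tetrasubstituted C8=C9 bond and the C12=C13 enol ether, as in the estradiol methyl ether series, and neither alkoxide is benzylic so no C–O bond is lost.

**Step 7**
Reactants: 9 12-methoxy-5β,10α-podocarpa-8,12-diene-1α,6α-diol
Product: 11 1α,6α-diacetoxy-5β,10α-podocarp-8-en-12-one, via diacetate dienol ether 10 (not isolated)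
Conditions: Ac2O, DMAP, pyridine, 50 °C; concentrate; (CO2H)2, THF–H2O, 23 °C
Reagents that add atoms: acetic anhydride CC(=O)OC(C)=O; water O
Why: DMAP-catalysed acetylation of both hindered alcohols is done while the base-stable enol ether masks the ketone, and mild enol ether hydrolysis with oxalic acid then gives the β,γ-unsaturated ketone without moving the C8=C9 bond.

**Step 8**
Reactants: 11 1α,6α-diacetoxy-5β,10α-podocarp-8-en-12-one; 12 propynal
Product: 14 1α,6α-diacetoxy-11β-(1-hydroxyprop-2-yn-1-yl)-5β,10α-podocarp-8-en-12-one, via dibutylboron dienolate 13 (not isolated)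
Conditions: Bu2BOTf, i-Pr2NEt, CH2Cl2, −78 → 0 °C; 12 in CH2Cl2, −78 °C; pH 7 buffer, MeOH, H2O2, 0 °C
Reagents that add atoms: none
Why: In this boron aldol addition soft enolisation removes the doubly activated C11–H without touching the acetates, the closed Zimmerman–Traxler transition state enforces 1,2-addition at the α-carbon of the dienolate, and the aldehyde approaches the β face opposite the C20 methyl group, which sets C11 with a pseudo-axial side chain (also the thermodynamic epimer), while the anti C15 carbinol is erased in step 12.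

**Step 9**
Reactants: 14 1α,6α-diacetoxy-11β-(1-hydroxyprop-2-yn-1-yl)-5β,10α-podocarp-8-en-12-one
Product: 16 1α,6α-diacetoxy-13α-bromo-11β-[1-(trimethylsilyloxy)prop-2-yn-1-yl]-5β,10α-podocarp-8-en-12-one, via bis-silyl enol ether 15 (not isolated)
Conditions: TMSOTf, Et3N, CH2Cl2, 0 °C; pentane filtration; NBS, THF, −78 °C
Reagents that add atoms: trimethylsilyl trifluoromethanesulfonate C[Si](C)(C)OS(=O)(=O)C(F)(F)F; N-bromosuccinimide O=C1CCC(=O)N1Br
Why: O-silylation blocks retro-aldol cleavage, soft enolisation goes toward C13 because the remaining C11–H lies near the carbonyl plane, and electrophilic bromination of the silyl enol ether occurs opposite the β side chain (the C13 configuration is lost in step 11).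

**Step 10**
Reactants: 16 1α,6α-diacetoxy-13α-bromo-11β-[1-(trimethylsilyloxy)prop-2-yn-1-yl]-5β,10α-podocarp-8-en-12-one
Product: 17 1α,6α-diacetoxy-13α-bromo-11β-[1-(trimethylsilyloxy)prop-2-yn-1-yl]-5β,10α-podocarp-8-en-12β-ol
Conditions: LiAlH(Ot-Bu)3, THF, −78 → −30 °C
Reagents that add atoms: none
Why: Under steric approach control on the still monocyclic ring C, hydride attacks C12 axially from the α face, anti to the pseudo-axial C11 side chain, and gives the equatorial 12β-alcohol of the target, a result that the bridged ketone would not be expected to give because its open face is the opposite one.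

**Step 11**
Reactants: 17 1α,6α-diacetoxy-13α-bromo-11β-[1-(trimethylsilyloxy)prop-2-yn-1-yl]-5β,10α-podocarp-8-en-12β-ol
Product: 19 15-dihydro-1α,6α-diacetoxyjungermannenone C (12β,15-diol), via bridged silyl ether 18 (not isolated)
Conditions: Bu3SnH (syringe pump), AIBN, toluene, 80 °C; then 1 M HCl, THF, 0 °C
Reagents that add atoms: none
Why: In this tin hydride mediated 5-exo-dig radical cyclisation the C13 radical can reach the alkyne only on the β face where the C11 chain stands, which fixes C13 and closes the bicyclo[3.2.1]octene, and the vinyl radical takes up hydrogen to leave the exocyclic methylene.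

**Step 12**
Reactants: 19 15-dihydro-1α,6α-diacetoxyjungermannenone C (12β,15-diol)
Product: 20 1α,6α-diacetoxyjungermannenone C
Conditions: activated MnO2, CH2Cl2, 23 °C
Reagents that add atoms: none
Why: MnO2 chemoselectively oxidises only the allylic C15 alcohol to the α-methylene ketone, the non-allylic 12-OH stays free, and it cannot eliminate because a C11=C12 bond would violate Bredt's rule.

**Compound list**
1 | β-cyclocitral (2,6,6-trimethylcyclohex-1-ene-1-carbaldehyde) | O=CC1=C(C)CCCC1(C)C | starting material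
2 | (1S)-3-formyl-2,4,4-trimethylcyclohex-2-en-1-yl benzoate | O=CC1=C(C)[C@@H](OC(=O)c2ccccc2)CCC1(C)C | intermediate
3 | 4-methoxybenzyl chloride | COc1ccc(CCl)cc1 | starting material
4 | 4-methoxybenzylzinc chloride | COc1ccc(C[Zn]Cl)cc1 | intermediate
5 | (1S)-3-[1-hydroxy-2-(4-methoxyphenyl)ethyl]-2,4,4-trimethylcyclohex-2-en-1-yl benzoate (C6 epimers) | COc1ccc(CC(O)C2=C(C)[C@@H](OC(=O)c3ccccc3)CCC2(C)C)cc1 | intermediate
6 | (1S)-3-[(4-methoxyphenyl)acetyl]-2,4,4-trimethylcyclohex-2-en-1-yl benzoate | COc1ccc(CC(=O)C2=C(C)[C@@H](OC(=O)c3ccccc3)CCC2(C)C)cc1 | intermediate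
7 | 1α-benzoyloxy-12-methoxy-5β,10α-podocarpa-8,11,13-trien-6-one | COc1cc3c(CC(=O)[C@@H]4C(C)(C)CC[C@H](OC(=O)c5ccccc5)[C@@]34C)cc1 | intermediate
8 | 12-methoxy-5β,10α-podocarpa-8,11,13-triene-1α,6α-diol | COc1cc3c(C[C@H](O)[C@@H]4C(C)(C)CC[C@H](O)[C@@]34C)cc1 | intermediate
9 | 12-methoxy-5β,10α-podocarpa-8,12-diene-1α,6α-diol | COC1CC3=C(C[C@H](O)[C@@H]4C(C)(C)CC[C@H](O)[C@@]34C)CC=1 | intermediate
10 | 1α,6α-diacetoxy-12-methoxy-5β,10α-podocarpa-8,12-diene | COC1CC3=C(C[C@H](OC(C)=O)[C@@H]4C(C)(C)CC[C@H](OC(C)=O)[C@@]34C)CC=1 | intermediate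
11 | 1α,6α-diacetoxy-5β,10α-podocarp-8-en-12-one | O=C1CC3=C(C[C@H](OC(C)=O)[C@@H]4C(C)(C)CC[C@H](OC(C)=O)[C@@]34C)CC1 | intermediate
12 | propynal | C#CC=O | starting material
13 | dibutylboron 8,11-dienolate of 11 | CCCCB(CCCC)OC1=CC3=C(C[C@H](OC(C)=O)[C@@H]4C(C)(C)CC[C@H](OC(C)=O)[C@@]34C)CC1 | intermediate
14 | 1α,6α-diacetoxy-11β-(1-hydroxyprop-2-yn-1-yl)-5β,10α-podocarp-8-en-12-one (anti aldol) | O=C1[C@H]([C@@H](O)C#C)C3=C(C[C@H](OC(C)=O)[C@@H]4C(C)(C)CC[C@H](OC(C)=O)[C@@]34C)CC1 | intermediate
15 | 12-trimethylsilyloxy-12-ene, 15-O-trimethylsilyl ether derived from 14 | C[Si](C)(C)OC1[C@H]([C@@H](O[Si](C)(C)C)C#C)C3=C(C[C@H](OC(C)=O)[C@@H]4C(C)(C)CC[C@H](OC(C)=O)[C@@]34C)CC=1 | intermediate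
16 | 13α-bromo-12-ketone, 15-O-trimethylsilyl ether | O=C1[C@H]([C@@H](O[Si](C)(C)C)C#C)C3=C(C[C@H](OC(C)=O)[C@@H]4C(C)(C)CC[C@H](OC(C)=O)[C@@]34C)C[C@H]1Br | intermediate
17 | 13α-bromo-12β-alcohol, 15-O-trimethylsilyl ether | O[C@@H]1[C@H]([C@@H](O[Si](C)(C)C)C#C)C3=C(C[C@H](OC(C)=O)[C@@H]4C(C)(C)CC[C@H](OC(C)=O)[C@@]34C)C[C@H]1Br | intermediate
18 | 15-O-trimethylsilyl ether of 19 | C=C1[C@H](O[Si](C)(C)C)[C@@H]2C3=C(C[C@H](OC(C)=O)[C@@H]4C(C)(C)CC[C@H](OC(C)=O)[C@@]34C)C[C@H]1[C@@H]2O | intermediate
19 | 15-dihydro-1α,6α-diacetoxyjungermannenone C (12β,15-diol, 15-OH endo) | C=C1[C@H](O)[C@@H]2C3=C(C[C@H](OC(C)=O)[C@@H]4C(C)(C)CC[C@H](OC(C)=O)[C@@]34C)C[C@H]1[C@@H]2O | intermediate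
20 | 1α,6α-diacetoxyjungermannenone C | C=C1C(=O)[C@@H]2C3=C(C[C@H](OC(C)=O)[C@@H]4C(C)(C)CC[C@H](OC(C)=O)[C@@]34C)C[C@H]1[C@@H]2O | target

**Total step count:** 12. **Longest linear sequence:** 12 steps, from β-cyclocitral 1.

**The three steps most likely to fail**

Step 1 (new reaction). The risks are low conversion of the hindered enal, oxidation of the catalyst, attack at the C20 methyl group, and low ee at the remote γ-carbon.
The fallback uses known chemistry and sets out from 1. Wohl–Ziegler bromination (NBS, AIBN, PhCF3, 80 °C) gives racemic 3-bromo-2,6,6-trimethylcyclohex-1-ene-1-carbaldehyde F1. Displacement with PhCO2K and 18-crown-6 in MeCN at 0 °C gives the racemic benzoate F2. Preparative chromatography on a cellulose tris(3,5-dimethylphenylcarbamate) phase separates 2 from the (1R)-benzoate F3. The route is rejoined at 2.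

Step 4. The arene is attacked at a position meta to the methoxy group, so the protonated enone may be too weak an electrophile before the allylic ester suffers.
The fallback sets out from 5. BF3·OEt2 in CH2Cl2 at −78 °C ionises the allylic alcohol to a tetrasubstituted allyl cation, a much stronger electrophile, which the arene captures at C10 anti to the benzoate. This gives 1α-benzoyloxy-12-methoxy-10α-podocarpa-5,8,11,13-tetraene F4. BH3·THF adds from the β face, opposite C20, to give the 6β-borane F5. NaBO3·4H2O oxidises it to 1α-benzoyloxy-12-methoxy-5β,10α-podocarpa-8,11,13-trien-6β-ol F6. Dess–Martin oxidation rejoins the route at 7.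

Step 8. The reversible aldol addition has to form a bond at C11, next to C10 and peri to the C1 acetate.
The fallback sets out from 11 and replaces the aldol by an irreversible alkylation, bringing in the C15 oxygen late by allylic C–H oxidation.
- LiHMDS (THF, −78 °C) and propargyl bromide give 1α,6α-diacetoxy-11β-(prop-2-yn-1-yl)-5β,10α-podocarp-8-en-12-one F7.
- TMSOTf and Et3N give its 12-trimethylsilyloxy-12-ene F8.
- NBS gives the 13α-bromo ketone F9.
- LiAlH(Ot-Bu)3 gives the 13α-bromo-12β-alcohol F10.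
- Bu3SnH and AIBN close ring D to 15-deoxo-1α,6α-diacetoxyjungermannenone C F11.
- SeO2 and t-BuOOH hydroxylate the allylic CH2 from the exo face to the 15-exo-alcohol F12.
- MnO2 rejoins the route at 20.

**Further compounds**
F1 | step 1 | 3-bromo-2,6,6-trimethylcyclohex-1-ene-1-carbaldehyde (racemic) | O=CC1=C(C)C(Br)CCC1(C)C
F2 | step 1 | 3-formyl-2,4,4-trimethylcyclohex-2-en-1-yl benzoate (racemic) | O=CC1=C(C)C(OC(=O)c2ccccc2)CCC1(C)C
F3 | step 1 | (1R)-3-formyl-2,4,4-trimethylcyclohex-2-en-1-yl benzoate | O=CC1=C(C)[C@H](OC(=O)c2ccccc2)CCC1(C)C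
F4 | step 4 | 1α-benzoyloxy-12-methoxy-10α-podocarpa-5,8,11,13-tetraene | COc1cc3c(CC=C4C(C)(C)CC[C@H](OC(=O)c5ccccc5)[C@@]34C)cc1
F5 | step 4 | 1α-benzoyloxy-6β-boranyl-12-methoxy-5β,10α-podocarpa-8,11,13-triene | COc1cc3c(C[C@@H](B)[C@@H]4C(C)(C)CC[C@H](OC(=O)c5ccccc5)[C@@]34C)cc1
F6 | step 4 | 1α-benzoyloxy-12-methoxy-5β,10α-podocarpa-8,11,13-trien-6β-ol | COc1cc3c(C[C@@H](O)[C@@H]4C(C)(C)CC[C@H](OC(=O)c5ccccc5)[C@@]34C)cc1
F7 | step 8 | 1α,6α-diacetoxy-11β-(prop-2-yn-1-yl)-5β,10α-podocarp-8-en-12-one | O=C1[C@H](CC#C)C3=C(C[C@H](OC(C)=O)[C@@H]4C(C)(C)CC[C@H](OC(C)=O)[C@@]34C)CC1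
F8 | step 8 | 12-trimethylsilyloxy-12-ene derived from F7 | C[Si](C)(C)OC1[C@H](CC#C)C3=C(C[C@H](OC(C)=O)[C@@H]4C(C)(C)CC[C@H](OC(C)=O)[C@@]34C)CC=1
F9 | step 8 | 13α-bromo ketone derived from F8 | O=C1[C@H](CC#C)C3=C(C[C@H](OC(C)=O)[C@@H]4C(C)(C)CC[C@H](OC(C)=O)[C@@]34C)C[C@H]1Br
F10 | step 8 | 13α-bromo-12β-alcohol derived from F9 | O[C@@H]1[C@H](CC#C)C3=C(C[C@H](OC(C)=O)[C@@H]4C(C)(C)CC[C@H](OC(C)=O)[C@@]34C)C[C@H]1Br
F11 | step 8 | 15-deoxo-1α,6α-diacetoxyjungermannenone C | C=C1C[C@@H]2C3=C(C[C@H](OC(C)=O)[C@@H]4C(C)(C)CC[C@H](OC(C)=O)[C@@]34C)C[C@H]1[C@@H]2O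
F12 | step 8 | 15-exo-alcohol (C15 epimer of 19) | C=C1[C@@H](O)[C@@H]2C3=C(C[C@H](OC(C)=O)[C@@H]4C(C)(C)CC[C@H](OC(C)=O)[C@@]34C)C[C@H]1[C@@H]2O
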